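The runs stem from a simulated flask on assumed constants; noise was put on by code.

**The decision.** I decided to reckon this flask by the age of its target, not by its conversion, since the target is lost once it is made.

| setting | larch | maple | flask |
|---|---|---|---|
| substrate | 0.25 M | 1 M | 0.50 M |
| gas phase | 110 mM (held) | 110 mM (held) | 110 mM (held) |
| remark | run made earlier | run made earlier |  |
| time |  |  | 3.0 min |

| run | time / min | target / % | substrate / % |
|---|---|---|---|
| larch | 0.250 | 24.6 | 74.2 |
| larch | 0.417 | 42.2 | 56.2 |
| larch | 0.833 | 77.7 | 17.0 |
| larch | 1.50 | 86.3 | 0 |
| larch | 3.00 | 69.1 | 0.3 |
| maple | 0.667 | 18.7 | 80.4 |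
| maple | 1.33 | 36.3 | 60.2 |
| maple | 2.00 | 51.0 | 40.6 |
| maple | 2.50 | 61.1 | 26.8 |
| maple | 3.00 | 69.8 | 12.8 |

(standard deviation of a reading: 0.3 percentage points)

- the numbers in the tables scatter with a standard deviation of 0.3 percentage points
- at the start none of the gas phase is in solution

1. target at 3.0 min, in percent of the substrate charged
2. the change that raises the amount of target at 3.0 min, in percent of the substrate charged most ("none" if none brings more than 2 percentage points) (north / east / none)
3. amount of target at 3.0 min, in percent of the substrate charged, after east

- north: doubling the saturation concentration of gas phase, all else as stated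
- east: doubling the transfer coefficient of the gas phase, all else as stated

**What the runs show.** Over the stretches I read, the maple run lost substrate at 0.290 M min⁻¹ and the larch run at 0.245 M min⁻¹, although their charges differ 4.00 times, so I took the transfer of the gas phase as the rate-limiting step over those stretches. Once the larch substrate read 0%, the larch target still fell, and from those readings I took a loss constant of 0.148 min⁻¹.

**Two extremes.** Turnover at the first instant gives an age of 3.0 min and 64.1%; turnover spread evenly up to the stop gives 1.50 min and 80.1%. At c(substrate) = 0.50 M and the maple rate, I reckoned the flask to need 1.73 min, less than the time allowed, so I placed it between them. I reckoned the flask's mean age, the stop time less the midpoint of turnover, at 2.14 min, and I committed to 72.9%. In this reckoning a faster supply moves that midpoint earlier, so I expected north and east to lose target, and chose none, with east between 64.1% and 72.9%.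

**The forecast.** The forecast gave 73.6%, none and 69.3%, saying “Target then simply ages longer”, and its first figure stood higher than mine.

**The result.** The flask gave 73.5% and the choice was none, with 26.5% standing as over-reaction product at 3.00 min.

    target → over-reaction product (k = 0.00247 s⁻¹)
    gas phase ⇌ dissolved gas, rate k2*(csat - [dissolved gas]) (kL = 0.0461 s⁻¹)
    substrate + dissolved gas → target (k = 3.32 M⁻¹ s⁻¹)

With the supply doubled by east, I reckoned turnover at 0.865 min, so the mean age goes from 2.14 min to 2.57 min, which reckons to 68.4%, and the flask after east gave 68.9%.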